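**Strategy.** Two double bonds of the iridoid core, C7=C8 in the cyclopentane ring and the enol ether C3=C4 (next to O2) in the dihydropyran ring, sit on opposite sides of the shared C5–C9 bond and have no atom in common, so each is made from its own pair of terminal alkenes. One tandem ring-closing metathesis therefore turns an acyclic tetraene into the whole cis-fused bicycle with C10 and C11 attached. The tetraene is a C1 acetal bearing vinyl and 4-methoxybenzyl groups, a C5 allyl group and two silyloxymethyl methylidenes; C5 and C9 come from an enantioselective boron Ireland–Claisen rearrangement. Directed epoxidation, Payne rearrangement and two acylations complete luzonoid A.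

Key step: step 15

Remark 1 (assumption): the acetal carbon C1 cannot be set selectively in the open chain and does not need to be; compounds 22–34 are drawn as the C1 epimer that maps onto the target, the other epimer is carried along, and both converge at hemiacetal 35, where C1 is set in step 23.

Remark 2 (assumption): with iPr2NEt in CH2Cl2 the bromoborane is taken to give the Z(O)-boron enolate; the two enantiomers of the controller are equally accessible, and the first run shows which of them delivers the (2S,3S)-acid 16.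

Remark 3: iridoid numbering is used throughout; "convex face" means the face that carries H5 and H9.

**Step 1**
Reactants: 1 2-methylidenepropane-1,3-diol
Product: 2 2-[(triisopropylsilyloxy)methyl]prop-2-en-1-ol
Conditions: NaH (1.0 equiv), THF, 0 °C; TIPSCl (1.0 equiv), rt
Reagents that add atoms: triisopropylsilyl chloride, CC(C)[Si](Cl)(C(C)C)C(C)C
Why: Mono-silylation of a symmetric diol through its sparingly soluble monosodium alkoxide (Williamson-type O-silylation) should stop after one silyl group.

**Step 2**
Reactants: 2 2-[(triisopropylsilyloxy)methyl]prop-2-en-1-ol; 3 but-3-enoic acid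
Product: 4 2-[(triisopropylsilyloxy)methyl]prop-2-en-1-yl but-3-enoate
Conditions: DCC, DMAP (5 mol%), CH2Cl2, 0 °C
Reagents that add atoms: none
Why: Steglich esterification at 0 °C with little DMAP should acylate the primary allylic alcohol without moving the β,γ-double bond of the acid into conjugation.

**Step 3**
Reactants: 4 2-[(triisopropylsilyloxy)methyl]prop-2-en-1-yl but-3-enoate
Product: 5 5-[(triisopropylsilyloxy)methyl]-3,6-dihydro-2H-pyran-2-one
Conditions: (H2IMes)(PCy3)Cl2Ru=CHPh (second-generation Grubbs catalyst, 2 mol%), CH2Cl2 (0.01 M), 40 °C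
Reagents that add atoms: none
Why: Ring-closing metathesis to a six-membered lactone should be easy, and because the new trisubstituted alkene is endocyclic the ring CH2O and the ring CH2 are locked cis to each other.

**Step 4**
Reactants: 5 5-[(triisopropylsilyloxy)methyl]-3,6-dihydro-2H-pyran-2-one
Product: 6 5-[(triisopropylsilyloxy)methyl]-3,6-dihydro-2H-pyran-2-ol (racemic lactol)
Conditions: iBu2AlH (1.1 equiv), CH2Cl2, −78 °C; aq. KNaC4H4O6
Reagents that add atoms: none
Why: At −78 °C the aluminium lactolate formed by hydride addition to the δ-lactone is stable, so the reduction should stop at the lactol (partial lactone reduction).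

**Step 5**
Reactants: 6 5-[(triisopropylsilyloxy)methyl]-3,6-dihydro-2H-pyran-2-ol
Product: 7 (2E)-2-[(triisopropylsilyloxy)methyl]hexa-2,5-dien-1-ol (allyl chain cis to CH2OH)
Conditions: Ph3PCH3Br, KOtBu, THF, 0 °C; then 6, 0 °C → rt
Reagents that add atoms: methylidenetriphenylphosphorane (from Ph3PCH3Br and KOtBu), C=P(c1ccccc1)(c1ccccc1)c1ccccc1
Why: Wittig methylenation of the lactol through its open hydroxy-aldehyde form should give the skipped diene, the geometry of the trisubstituted alkene being inherited unchanged from the ring.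

**Step 6**
Reactants: 8 monomethyl itaconate
Product: 10 methyl 3-(hydroxymethyl)but-3-enoate, via mixed anhydride 9 (not isolated)
Conditions: iBuOCOCl, N-methylmorpholine, THF, −15 °C; then NaBH4, H2O, 0 °C
Reagents that add atoms: none
Why: Activation of the free conjugated acid as a mixed carbonic anhydride and 1,2-reduction with NaBH4 should give the allylic alcohol while the methyl ester is untouched (mixed-anhydride reduction).

**Step 7**
Reactants: 10 methyl 3-(hydroxymethyl)but-3-enoate
Product: 11 methyl 3-[(tert-butyldimethylsilyloxy)methyl]but-3-enoate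
Conditions: TBSCl, imidazole, CH2Cl2, 0 °C → rt (crude 10, without delay)
Reagents that add atoms: tert-butyldimethylsilyl chloride, CC(C)(C)[Si](C)(C)Cl
Why: Standard silylation of a primary alcohol, carried out at once so that the γ-hydroxy ester cannot lactonise.

**Step 8**
Reactants: 11 methyl 3-[(tert-butyldimethylsilyloxy)methyl]but-3-enoate
Product: 12 3-[(tert-butyldimethylsilyloxy)methyl]but-3-enoic acid
Conditions: LiOH, THF–H2O, 0 °C → rt; then aq. HCl to pH 4–5
Reagents that add atoms: lithium hydroxide (hydroxide oxygen), [Li+].[OH-]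
Why: Saponification of the unhindered methyl ester at 0 °C should be faster than migration of the β,γ-alkene into conjugation, and the primary TBS ether tolerates base and a brief pH 4–5 work-up.

**Step 9**
Reactants: 7 (2E)-2-[(triisopropylsilyloxy)methyl]hexa-2,5-dien-1-ol; 12 3-[(tert-butyldimethylsilyloxy)methyl]but-3-enoic acid
Product: 13 (2E)-2-[(triisopropylsilyloxy)methyl]hexa-2,5-dien-1-yl 3-[(tert-butyldimethylsilyloxy)methyl]but-3-enoate
Conditions: DCC, DMAP (5 mol%), CH2Cl2, 0 °C
Reagents that add atoms: none
Why: Steglich esterification joins the two fragments under the same mild conditions as in step 2.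

**Step 10**
Reactants: 13 (2E)-2-[(triisopropylsilyloxy)methyl]hexa-2,5-dien-1-yl 3-[(tert-butyldimethylsilyloxy)methyl]but-3-enoate
Product: 16 (2S,3S)-2-[3-(tert-butyldimethylsilyloxy)prop-1-en-2-yl]-3-(prop-2-en-1-yl)-4-[(triisopropylsilyloxy)methyl]pent-4-enoic acid (C2 = C9, C3 = C5), via boron ketene acetal 14 (not isolated), via acyloxyborane 15 (not isolated)
Conditions: trans-2-bromo-1,3-bis{[3,5-bis(trifluoromethyl)phenyl]sulfonyl}-4,5-diphenyl-1,3,2-diazaborolidine (one enantiomer, chosen for the required enolate face; made in the flask from the bis-sulfonamide and BBr3), iPr2NEt, CH2Cl2, −78 °C, then −20 °C; aqueous work-up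
Reagents that add atoms: none
Why: Soft enolisation should give the Z(O)-boron ketene acetal, whose Ireland–Claisen rearrangement through a chair transition state with the allyl chain axial sets C5 and C9 anti ((2S,3S)), the enolate face being chosen by the C2-symmetric bis-sulfonamide on boron.

**Step 11**
Reactants: 16 the (2S,3S)-acid; 17 2-bromoethanol
Product: 18 2-bromoethyl (2S,3S)-2-[3-(tert-butyldimethylsilyloxy)prop-1-en-2-yl]-3-(prop-2-en-1-yl)-4-[(triisopropylsilyloxy)methyl]pent-4-enoate
Conditions: PPh3, DIAD, THF, 0 °C → rt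
Reagents that add atoms: none
Why: Mitsunobu esterification activates the alcohol and not the acid, so the epimerisable, β,γ-unsaturated C9 centre is not put at risk.

**Step 12**
Reactants: 18 the 2-bromoethyl ester
Product: 20 1-(2-bromoethoxy)-1-acetoxy derivative of the C1 aldehyde (α-acetoxy ether, both C1 epimers, C5 and C9 as in 16), via aluminium hemiacetal 19 (not isolated)
Conditions: iBu2AlH, CH2Cl2, −78 °C; then pyridine, DMAP, Ac2O, −78 → −20 °C
Reagents that add atoms: acetic anhydride, CC(=O)OC(C)=O
Why: Reductive acetylation (hydride addition at −78 °C gives a stable aluminium hemiacetal that is acetylated in situ) should deliver the α-acetoxy ether without over-reduction or C9 epimerisation.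

**Step 13**
Reactants: 20 the α-acetoxy 2-bromoethyl ether; 21 4-methoxybenzyl alcohol
Product: 22 mixed 2-bromoethyl/4-methoxybenzyl acetal at C1 (C1 epimer shown, formed together with its C1 epimer)
Conditions: TMSOTf (10 mol%), 4 Å sieves, CH2Cl2, −78 °C; Et3N quench
Reagents that add atoms: none
Why: Glycosylation-type acetal exchange, in which the acetate is ionised far faster than an alkoxy group at −78 °C and the oxocarbenium ion is trapped by the alcohol before the weakly nucleophilic alkenes can add, should give the mixed acetal.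

**Step 14**
Reactants: 22 the mixed 2-bromoethyl/4-methoxybenzyl acetal
Product: 23 acyclic tetraene, mixed vinyl/4-methoxybenzyl acetal at C1 with C5 allyl, C8 and C4 methylidenes, C10–OTBS and C11–OTIPS
Conditions: KOtBu, THF, 0 °C → rt
Reagents that add atoms: none
Why: E2 dehydrohalogenation of a 2-bromoethyl ether with KOtBu is the classical route to vinyl ethers, and the acetal, silyl ethers and alkenes are inert to the base.

**Step 15**
Reactants: 23 the acyclic tetraene
Product: 25 cis-fused iridoid 3,7-diene, 1-O-(4-methoxybenzyl) acetal with C10–OTBS and C11–OTIPS (H5, H9 and the C1 alkoxy group on the same face), via cyclopentene triene 24 (not isolated)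
Conditions: (H2IMes)(PCy3)Cl2Ru=CHPh (second-generation Grubbs catalyst, 10 mol% in two portions), 1,4-benzoquinone (20 mol%), toluene (0.005 M), argon sparge, 40 °C, then 80 °C
Reagents that add atoms: none
Why: The benzylidene exchanges onto the monosubstituted C7 alkene and, through a ruthenacyclobutane with the adjacent C8 methylidene (Chauvin mechanism), closes the cyclopentene with loss of ethene; the ruthenium methylidene set free then adds to the vinyl ether to give an alkoxycarbene at C3, which adds across the C4 methylidene to form the C3=C4 enol ether and a second ethene. The closest known reaction types are ring-closing metathesis of acyclic olefinic enol ethers to cyclic enol ethers (glycal-type) and tandem double ring-closing metathesis of tetraenes. The five-membered carbocycle closes from the C7/C8 alkene pair and the six-membered 2H-pyran from the C3/C4 pair, each by intramolecular [2+2] cycloaddition and cycloreversion. No stereocentre is created, since the cis ring fusion is fixed by C5 and C9 from step 10, and both C1 epimers should cyclise. The step needs the pairings C7/C8 and C3/C4: the pairings C8/C4 and C7/C4 would give four-membered rings, and the C3/C8 (dihydrofuran) and C3/C7 (seven-membered) alternatives are avoided by running first at 40 °C, where the all-carbon closure consumes C7 and C8 while the alkoxycarbene is still unreactive, and only then heating for the slow enol-ether closure.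

**Step 16**
Reactants: 25 the bicyclic diene
Product: 26 C10 primary allylic alcohol (C11–OTIPS and C1 acetal retained)
Conditions: Bu4NF (1.05 equiv), THF, −20 → 0 °C
Reagents that add atoms: none
Why: Fluoride should cleave the less hindered primary TBS ether markedly faster than the primary TIPS ether, and basic fluoride leaves the acid-sensitive acetal and enol ether alone (chemoselective desilylation).

**Step 17**
Reactants: 26 the C10 allylic alcohol
Product: 27 7,8-epoxy-10-ol, epoxide oxygen on the convex face (syn to H5 and H9)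
Conditions: VO(acac)2 (5 mol%), tBuOOH (in decane), CH2Cl2, 0 °C → rt
Reagents that add atoms: tert-butyl hydroperoxide, CC(C)(C)OO
Why: Hydroxyl-directed epoxidation should reach only the allylic C7=C8 alkene (the electron-rich enol ether has no free hydroxyl nearby) and deliver oxygen to the open convex face, which sets C7 and provisionally C8.

**Step 18**
Reactants: 27 the 7,8-epoxy-10-ol
Product: 29 7,8,10-triol (7-OH convex, 8-OH concave, C10 convex), via spiro epoxide 28 (not isolated)
Conditions: NaOH (0.5 M), tBuOH–H2O, 60 °C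
Reagents that add atoms: water, O
Why: Payne rearrangement (the C10 alkoxide displaces the epoxide oxygen at C8 with inversion while the C7–O bond is kept) followed by hydroxide opening of the spiro epoxide at the unhindered C10 methylene should give the 7,8-trans triol, because direct attack at C7 would have to come from the concave face.

**Step 19**
Reactants: 29 the 7,8,10-triol
Product: 30 10-O-TBS-7,8-diol
Conditions: TBSCl (1.1 equiv), imidazole, CH2Cl2, −20 → 0 °C
Reagents that add atoms: tert-butyldimethylsilyl chloride, CC(C)(C)[Si](C)(C)Cl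
Why: Silylation should distinguish the primary C10 hydroxyl from the secondary C7 and tertiary C8 hydroxyls on steric grounds.

**Step 20**
Reactants: 31 (E)-4-hydroxycinnamic acid (p-coumaric acid)
Product: 33 (E)-4-(tert-butyldimethylsilyloxy)cinnamic acid, via bis-silyl coumarate 32 (not isolated)
Conditions: TBSCl (2.2 equiv), imidazole, DMF, rt; then AcOH–THF–H2O, rt
Reagents that add atoms: tert-butyldimethylsilyl chloride, CC(C)(C)[Si](C)(C)Cl
Why: Exhaustive silylation followed by hydrolysis of the labile silyl ester should leave only the phenol protected as its TBS ether.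

**Step 21**
Reactants: 30 the 10-O-TBS-7,8-diol; 33 (E)-4-(tert-butyldimethylsilyloxy)cinnamic acid
Product: 34 7-O-[(E)-4-(tert-butyldimethylsilyloxy)cinnamoyl] ester (8-OH free)
Conditions: DCC, DMAP, CH2Cl2, 0 °C → rt
Reagents that add atoms: none
Why: Steglich esterification should acylate the secondary C7 hydroxyl only, since the tertiary C8 hydroxyl does not react, and the C7 configuration is not touched.

**Step 22**
Reactants: 34 the 7-O-cinnamoyl 4-methoxybenzyl acetal
Product: 35 C1 hemiacetal (lactol; hydroxyl drawn on the convex face, anomers interconvert)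
Conditions: DDQ, CH2Cl2–aq. NaH2PO4/Na2HPO4 (pH 7), 0 °C
Reagents that add atoms: none
Why: DDQ oxidises the electron-rich benzylic position of the acetal and hydrolysis of the resulting cation releases 4-methoxybenzaldehyde and the hemiacetal, in which both C1 epimers of the earlier intermediates converge; the buffered, cold and short reaction is meant to spare the enol ether.

**Step 23**
Reactants: 35 the C1 hemiacetal; 36 3-methylbutanoic anhydride
Product: 37 1-O-(3-methylbutanoyl) acetal, tris-silyl-protected luzonoid A (O-acyl cis to H9)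
Conditions: Et3N, DMAP (cat.), CH2Cl2, −40 → −20 °C (on crude 35)
Reagents that add atoms: none
Why: Acylation of the interconverting hemiacetal anomers from the convex face should give the anomerically stabilised pseudoaxial ester (C1 is set here), while the tertiary C8 hydroxyl is too hindered to react at low temperature.

**Step 24**
Reactants: 37 tris-silyl-protected luzonoid A
Product: 38 luzonoid A
Conditions: Bu4NF, AcOH (1:1), THF, 0 °C → rt
Reagents that add atoms: none
Why: Buffered fluoride should remove the aryl TBS, the primary TBS and the primary TIPS groups under nearly neutral conditions that avoid acyl migration and cleavage of the C1 acyloxy acetal.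

**Compound list**

1 | 2-methylidenepropane-1,3-diol | C=C(CO)CO | starting material
2 | 2-[(triisopropylsilyloxy)methyl]prop-2-en-1-ol | OCC(=C)CO[Si](C(C)C)(C(C)C)C(C)C | intermediate
3 | but-3-enoic acid | C=CCC(=O)O | starting material
4 | 2-[(triisopropylsilyloxy)methyl]prop-2-en-1-yl but-3-enoate | C=CCC(=O)OCC(=C)CO[Si](C(C)C)(C(C)C)C(C)C | intermediate
5 | 5-[(triisopropylsilyloxy)methyl]-3,6-dihydro-2H-pyran-2-one | O=C1CC=C(CO[Si](C(C)C)(C(C)C)C(C)C)CO1 | intermediate
6 | 5-[(triisopropylsilyloxy)methyl]-3,6-dihydro-2H-pyran-2-ol (racemic) | OC1CC=C(CO[Si](C(C)C)(C(C)C)C(C)C)CO1 | intermediate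
7 | (2E)-2-[(triisopropylsilyloxy)methyl]hexa-2,5-dien-1-ol | C=CC/C=C(/CO[Si](C(C)C)(C(C)C)C(C)C)CO | intermediate
8 | monomethyl itaconate | COC(=O)CC(=C)C(=O)O | starting material
9 | isobutyl carbonic mixed anhydride of 8 | COC(=O)CC(=C)C(=O)OC(=O)OCC(C)C | intermediate (not isolated)
10 | methyl 3-(hydroxymethyl)but-3-enoate | COC(=O)CC(=C)CO | intermediate
11 | methyl 3-[(tert-butyldimethylsilyloxy)methyl]but-3-enoate | COC(=O)CC(=C)CO[Si](C)(C)C(C)(C)C | intermediate
12 | 3-[(tert-butyldimethylsilyloxy)methyl]but-3-enoic acid | OC(=O)CC(=C)CO[Si](C)(C)C(C)(C)C | intermediate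
13 | (2E)-2-[(triisopropylsilyloxy)methyl]hexa-2,5-dien-1-yl 3-[(tert-butyldimethylsilyloxy)methyl]but-3-enoate | C=CC/C=C(/CO[Si](C(C)C)(C(C)C)C(C)C)COC(=O)CC(=C)CO[Si](C)(C)C(C)(C)C | intermediate
14 | Z(O)-boron ketene acetal of 13 carrying the bis-sulfonamide on boron (the controller, a single trans enantiomer, is drawn without stereodescriptors here and in 15) | C=CC/C=C(/CO[Si](C(C)C)(C(C)C)C(C)C)CO/C(OB1N(S(=O)(=O)c2cc(cc(c2)C(F)(F)F)C(F)(F)F)C(c2ccccc2)C(c2ccccc2)N1S(=O)(=O)c1cc(cc(c1)C(F)(F)F)C(F)(F)F)=C/C(=C)CO[Si](C)(C)C(C)(C)C | intermediate (not isolated)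
15 | acyloxyborane of acid 16 | O=C(OB1N(S(=O)(=O)c2cc(cc(c2)C(F)(F)F)C(F)(F)F)C(c2ccccc2)C(c2ccccc2)N1S(=O)(=O)c1cc(cc(c1)C(F)(F)F)C(F)(F)F)[C@H](C(=C)CO[Si](C)(C)C(C)(C)C)[C@H](CC=C)C(=C)CO[Si](C(C)C)(C(C)C)C(C)C | intermediate (not isolated)
16 | (2S,3S)-2-[3-(tert-butyldimethylsilyloxy)prop-1-en-2-yl]-3-(prop-2-en-1-yl)-4-[(triisopropylsilyloxy)methyl]pent-4-enoic acid | OC(=O)[C@H](C(=C)CO[Si](C)(C)C(C)(C)C)[C@H](CC=C)C(=C)CO[Si](C(C)C)(C(C)C)C(C)C | intermediate
17 | 2-bromoethanol | OCCBr | starting material
18 | 2-bromoethyl ester of 16 | BrCCOC(=O)[C@H](C(=C)CO[Si](C)(C)C(C)(C)C)[C@H](CC=C)C(=C)CO[Si](C(C)C)(C(C)C)C(C)C | intermediate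
19 | diisobutylaluminium hemiacetal of 18 (C1 epimers) | CC(C)C[Al](CC(C)C)OC(OCCBr)[C@H](C(=C)CO[Si](C)(C)C(C)(C)C)[C@H](CC=C)C(=C)CO[Si](C(C)C)(C(C)C)C(C)C | intermediate (not isolated)
20 | α-acetoxy 2-bromoethyl ether at C1 (C1 epimers) | CC(=O)OC(OCCBr)[C@H](C(=C)CO[Si](C)(C)C(C)(C)C)[C@H](CC=C)C(=C)CO[Si](C(C)C)(C(C)C)C(C)C | intermediate
21 | 4-methoxybenzyl alcohol | COc1ccc(CO)cc1 | starting material
22 | mixed 2-bromoethyl/4-methoxybenzyl acetal (C1 epimer shown) | COc1ccc(CO[C@H](OCCBr)[C@H](C(=C)CO[Si](C)(C)C(C)(C)C)[C@H](CC=C)C(=C)CO[Si](C(C)C)(C(C)C)C(C)C)cc1 | intermediate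
23 | acyclic tetraene, mixed vinyl/4-methoxybenzyl acetal (C1 epimer shown) | COc1ccc(CO[C@H](OC=C)[C@H](C(=C)CO[Si](C)(C)C(C)(C)C)[C@H](CC=C)C(=C)CO[Si](C(C)C)(C(C)C)C(C)C)cc1 | intermediate
24 | cyclopentene triene (C7=C8 closed, vinyl acetal and C4 methylidene intact) | COc1ccc(CO[C@H](OC=C)[C@@H]2C(CO[Si](C)(C)C(C)(C)C)=CC[C@@H]2C(=C)CO[Si](C(C)C)(C(C)C)C(C)C)cc1 | intermediate (not isolated)
25 | cis-fused iridoid 3,7-diene, 1-O-(4-methoxybenzyl), 10-O-TBS, 11-O-TIPS | COc1ccc(CO[C@@H]2OC=C(CO[Si](C(C)C)(C(C)C)C(C)C)[C@H]3CC=C(CO[Si](C)(C)C(C)(C)C)[C@@H]23)cc1 | intermediate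
26 | 10-hydroxy 3,7-diene, 1-O-(4-methoxybenzyl), 11-O-TIPS | COc1ccc(CO[C@@H]2OC=C(CO[Si](C(C)C)(C(C)C)C(C)C)[C@H]3CC=C(CO)[C@@H]23)cc1 | intermediate
27 | 7,8-epoxy-10-ol, epoxide on the convex face | COc1ccc(CO[C@@H]2OC=C(CO[Si](C(C)C)(C(C)C)C(C)C)[C@H]3C[C@@H]4O[C@]4(CO)[C@@H]23)cc1 | intermediate
28 | 8,10-spiro epoxide with 7-OH (Payne isomer) | COc1ccc(CO[C@@H]2OC=C(CO[Si](C(C)C)(C(C)C)C(C)C)[C@H]3C[C@H](O)[C@]4(CO4)[C@@H]23)cc1 | intermediate (not isolated)
29 | 7,8,10-triol, 1-O-(4-methoxybenzyl), 11-O-TIPS | COc1ccc(CO[C@@H]2OC=C(CO[Si](C(C)C)(C(C)C)C(C)C)[C@H]3C[C@H](O)[C@](O)(CO)[C@@H]23)cc1 | intermediate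
30 | 10-O-TBS-7,8-diol | COc1ccc(CO[C@@H]2OC=C(CO[Si](C(C)C)(C(C)C)C(C)C)[C@H]3C[C@H](O)[C@](O)(CO[Si](C)(C)C(C)(C)C)[C@@H]23)cc1 | intermediate
31 | (E)-4-hydroxycinnamic acid | OC(=O)/C=C/c1ccc(O)cc1 | starting material
32 | tert-butyldimethylsilyl (E)-4-(tert-butyldimethylsilyloxy)cinnamate | CC(C)(C)[Si](C)(C)OC(=O)/C=C/c1ccc(O[Si](C)(C)C(C)(C)C)cc1 | intermediate (not isolated)
33 | (E)-4-(tert-butyldimethylsilyloxy)cinnamic acid | OC(=O)/C=C/c1ccc(O[Si](C)(C)C(C)(C)C)cc1 | intermediate
34 | 7-O-[(E)-4-(tert-butyldimethylsilyloxy)cinnamoyl]-10-O-TBS-11-O-TIPS 1-O-(4-methoxybenzyl) acetal | COc1ccc(CO[C@@H]2OC=C(CO[Si](C(C)C)(C(C)C)C(C)C)[C@H]3C[C@H](OC(=O)/C=C/c4ccc(O[Si](C)(C)C(C)(C)C)cc4)[C@](O)(CO[Si](C)(C)C(C)(C)C)[C@@H]23)cc1 | intermediate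
35 | C1 hemiacetal of 34 (anomer shown) | O[C@@H]1OC=C(CO[Si](C(C)C)(C(C)C)C(C)C)[C@H]2C[C@H](OC(=O)/C=C/c3ccc(O[Si](C)(C)C(C)(C)C)cc3)[C@](O)(CO[Si](C)(C)C(C)(C)C)[C@@H]12 | intermediate
36 | 3-methylbutanoic anhydride | CC(C)CC(=O)OC(=O)CC(C)C | starting material
37 | tris-silyl-protected luzonoid A | CC(C)CC(=O)O[C@@H]1OC=C(CO[Si](C(C)C)(C(C)C)C(C)C)[C@H]2C[C@H](OC(=O)/C=C/c3ccc(O[Si](C)(C)C(C)(C)C)cc3)[C@](O)(CO[Si](C)(C)C(C)(C)C)[C@@H]12 | intermediate
38 | luzonoid A | CC(C)CC(=O)O[C@@H]1OC=C(CO)[C@H]2C[C@H](OC(=O)/C=C/c3ccc(O)cc3)[C@](O)(CO)[C@@H]12 | target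

**Step count.** Total: 24 steps. Longest linear sequence: 20 steps (steps 1–5, 9–19, 21–24).

**Steps most likely to fail**

1. Step 15. The ruthenium may be held as the stable alkoxycarbene on the vinyl ether and fail to add across the hindered 1,1-disubstituted C4 alkene, so that the reaction stops at 24, or the alkoxycarbene may close onto C8 before the cyclopentene has formed. Fallback (pyran ring closed without metathesis): set out from ester 18. Ring-closing metathesis with (PCy3)2Cl2Ru=CHPh (first-generation Grubbs catalyst, CH2Cl2, 40 °C) closes only the cyclopentene and should give cyclopentene ester F1. 9-BBN followed by NaBO3 hydroborates the remaining C4 methylidene, leaving the trisubstituted ring alkene, to give hydroxy ester F2. iBu2AlH reduces the ester to diol F3, and Dess–Martin periodinane with NaHCO3 oxidises both hydroxyls to dialdehyde F4. With alcohol 21, pyridinium p-toluenesulfonate and 4 Å sieves, the C3 enol adds to the C1 aldehyde and the hemiacetal is trapped as the 4-methoxybenzyl acetal (the classical dialdehyde closure of iridoids), which comes back to the route at 25.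

2. Step 13. The C1 oxocarbenium ion may be captured by the neighbouring alkenes (Prins-type cyclisation), or the acid may scramble the mixed acetal into the two symmetric acetals. Fallback (halide displacement under base instead of acid-catalysed exchange): set out from acetate 20. TMSBr in CH2Cl2 at −40 °C should convert it into α-bromo ether F5, which is displaced by alcohol 21 in the presence of iPr2NEt with no Lewis or Brønsted acid present, as in the formation of alkoxymethyl ethers; this comes back to the route at 22.

3. Step 23. Under the basic acylation conditions the hemiacetal may open to the dialdehyde and decompose, or the acyl group may enter with poor selectivity between the two anomers. Fallback (the C1 hydroxyl is made the leaving group instead of the nucleophile): set out from hemiacetal 35. Anomeric Mitsunobu esterification with 3-methylbutanoic acid (PPh3, DIAD, THF, −20 °C) activates the C1 hydroxyl under neutral conditions and lets the carboxylate enter on the convex face; it makes no new compound (F0) and comes back to the route at 37.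

**Further compounds**

F1 | step 15 | 2-bromoethyl cyclopentene ester (C7=C8 closed, C4 methylidene intact) | BrCCOC(=O)[C@@H]1C(CO[Si](C)(C)C(C)(C)C)=CC[C@@H]1C(=C)CO[Si](C(C)C)(C(C)C)C(C)C
F2 | step 15 | C3 primary alcohol from hydroboration of the C4 methylidene (C4 epimers) | BrCCOC(=O)[C@@H]1C(CO[Si](C)(C)C(C)(C)C)=CC[C@@H]1C(CO)CO[Si](C(C)C)(C(C)C)C(C)C
F3 | step 15 | C1,C3-diol (C4 epimers) | OC[C@@H]1C(CO[Si](C)(C)C(C)(C)C)=CC[C@@H]1C(CO)CO[Si](C(C)C)(C(C)C)C(C)C
F4 | step 15 | C1,C3-dialdehyde (C4 epimers) | O=C[C@@H]1C(CO[Si](C)(C)C(C)(C)C)=CC[C@@H]1C(C=O)CO[Si](C(C)C)(C(C)C)C(C)C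
F5 | step 13 | α-bromo 2-bromoethyl ether at C1 (C1 epimers) | BrCCOC(Br)[C@H](C(=C)CO[Si](C)(C)C(C)(C)C)[C@H](CC=C)C(=C)CO[Si](C(C)C)(C(C)C)C(C)C
F0 | step 23 | none | none
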